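**Retrosynthetic overview**
1. Feature: flavan C2 carries the 4-hydroxyphenyl ring B. A C2 carbinol can therefore lose water to a ring B para-quinone methide, which the ring A phenol oxygen (the future O1) attacks. The flavan is cut at O1–C2 (pyran ring C), and either carbinol epimer can be used.
2. The open-chain triol (C4 set) comes from a 4-arylchroman-2-ol and a 4-silyloxyphenyl Grignard reagent. The lactol comes from 3,5-dimethoxyphenol and a ring D cinnamaldehyde by iminium-catalysed Friedel–Crafts alkylation/lactolisation, which sets C4.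
3. Ring D is carried as one allyl ether (the future flavanone O1) and two benzyl ethers. After ring C is closed, the freed phenol directs ortho-formylation without acid; styryl addition and oxidation give the 2'-hydroxychalcone.
4. The flavanone heterocycle is cut at its O1–C2 bond (asymmetric oxa-Michael addition); hydrogenolysis of three benzyl ethers ends the route.
5. Ring order: lactol (temporary), then flavan ring C (key step), then the flavanone pyranone ring.

Key step: step 8

Remark 1: (R)-TRIP in step 8 is assumed to favour 2S at the flavan; the sense is to be checked on a small scale and the mirror-image catalyst taken if it is opposite. In step 14 whichever pseudo-enantiomer of the thiourea favours 2S at the flavanone is meant, the sense again being checked on a small scale.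
Remark 2: the flavans are described as (2S) with ring D at C4 trans to ring B, because the CIP descriptor at C4 changes with the ring D substituents while the geometry stays the same.

**Route**

Step 1
Reactants: 1 2,4,6-trihydroxybenzaldehyde
Product: 2 2,4-bis(benzyloxy)-6-hydroxybenzaldehyde
Conditions: BnBr (2.0 equiv), K2CO3, DMF, 0 °C → rt
Reagents that add atoms: benzyl bromide, BrCc1ccccc1
Why: Williamson etherification, in which the 4-OH and one ortho OH are alkylated while the last ortho OH is held in a hydrogen bond to the formyl group and is the least nucleophilic, so two equivalents of benzyl bromide should stop at the bis-ether.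

Step 2
Reactants: 2 2,4-bis(benzyloxy)-6-hydroxybenzaldehyde
Product: 3 2-(allyloxy)-4,6-bis(benzyloxy)benzaldehyde
Conditions: allyl bromide, K2CO3, DMF, 60 °C
Reagents that add atoms: allyl bromide, C=CCBr
Why: Williamson etherification of the remaining chelated phenol, which needs only mild heating; the allyl ether marks the ring D oxygen that later becomes the flavanone O1.

Step 3
Reactants: 3 2-(allyloxy)-4,6-bis(benzyloxy)benzaldehyde
Product: 5 (E)-3-[2-(allyloxy)-4,6-bis(benzyloxy)phenyl]prop-2-enal, via vinyl dioxolane 4 (not isolated)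
Conditions: (1,3-dioxolan-2-ylmethyl)triphenylphosphonium bromide, t-BuOK, THF, 0 °C → rt; then 1 M HCl, THF, rt
Reagents that add atoms: (1,3-dioxolan-2-ylmethyl)triphenylphosphonium bromide, [Br-].C1COC(C[P+](c2ccccc2)(c2ccccc2)c2ccccc2)O1; water, O
Why: Wittig olefination with the dioxolanylmethyl ylide followed by acid hydrolysis of the vinyl acetal is the standard two-carbon homologation of an aryl aldehyde to a cinnamaldehyde, and the acid should also equilibrate the enal to the E isomer.

Step 4
Reactants: 5 (E)-3-[2-(allyloxy)-4,6-bis(benzyloxy)phenyl]prop-2-enal; 6 3,5-dimethoxyphenol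
Product: 8 (4S)-4-[2-(allyloxy)-4,6-bis(benzyloxy)phenyl]-5,7-dimethoxychroman-2-ol (both C2 anomers), via open-chain aldehyde 7 (not isolated)
Conditions: (S)-α,α-diphenylprolinol trimethylsilyl ether (20 mol%), PhCO2H (20 mol%), toluene, 0 °C → rt
Reagents that add atoms: none
Why: Iminium-catalysed Friedel–Crafts alkylation/hemiacetalisation, known for electron-rich phenols and enals: the carbon ortho to the hydroxyl of 6 should add to the β-carbon of the E iminium ion on the face away from the diphenyl(silyloxy)methyl group, which sets C4 as drawn, and the phenol then closes the lactol.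

Step 5
Reactants: 9 4-bromophenol
Product: 10 (4-bromophenoxy)(tert-butyl)dimethylsilane
Conditions: TBSCl, imidazole, CH2Cl2, rt
Reagents that add atoms: tert-butyldimethylsilyl chloride, CC(C)(C)[Si](C)(C)Cl
Why: Standard silylation of a phenol, which masks the acidic OH so that the aryl bromide can be turned into a Grignard reagent.

Step 6
Reactants: 8 (4S)-4-[2-(allyloxy)-4,6-bis(benzyloxy)phenyl]-5,7-dimethoxychroman-2-ol; 10 (4-bromophenoxy)(tert-butyl)dimethylsilane
Product: 12 (3R)-3-[2-(allyloxy)-4,6-bis(benzyloxy)phenyl]-1-[4-(tert-butyldimethylsilyloxy)phenyl]-3-(2-hydroxy-4,6-dimethoxyphenyl)propan-1-ol (both C1 epimers), via aryl Grignard reagent 11 (not isolated)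
Conditions: 10 (3 equiv), Mg, THF, rt; then 8, THF, 0 °C → rt; water/pH 7 buffer; silica deactivated with Et3N
Reagents that add atoms: none
Why: Grignard addition to a lactol, in which the first equivalent of 11 deprotonates 8 so that it opens to the magnesium salt of aldehyde 7 and a further equivalent adds to the formyl group; the carbinol centre forms without control, which is harmless because it becomes planar in step 8.

Step 7
Reactants: 12 (3R)-3-[2-(allyloxy)-4,6-bis(benzyloxy)phenyl]-1-[4-(tert-butyldimethylsilyloxy)phenyl]-3-(2-hydroxy-4,6-dimethoxyphenyl)propan-1-ol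
Product: 13 (3R)-3-[2-(allyloxy)-4,6-bis(benzyloxy)phenyl]-3-(2-hydroxy-4,6-dimethoxyphenyl)-1-(4-hydroxyphenyl)propan-1-ol (both C1 epimers)
Conditions: TBAF, AcOH (1:1), THF, 0 °C
Reagents that add atoms: none
Why: Fluoride cleavage of the aryl silyl ether, buffered with acetic acid so that neither phenoxide-driven nor acid-driven loss of the benzylic hydroxyl should set in before the chiral catalyst is present.

Step 8
Reactants: 13 (3R)-3-[2-(allyloxy)-4,6-bis(benzyloxy)phenyl]-3-(2-hydroxy-4,6-dimethoxyphenyl)-1-(4-hydroxyphenyl)propan-1-ol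
Product: 15 4-{(2S)-4-[2-(allyloxy)-4,6-bis(benzyloxy)phenyl]-5,7-dimethoxychroman-2-yl}phenol (2,4-trans), via para-quinone methide 14 (not isolated)
Conditions: (R)-3,3'-bis(2,4,6-triisopropylphenyl)-1,1'-binaphthyl-2,2'-diyl hydrogen phosphate ((R)-TRIP, 5 mol%), 5 Å molecular sieves, CH2Cl2/toluene, −20 → 0 °C
Reagents that add atoms: none
Why: The phosphoric acid hydrogen-bonds to the benzylic hydroxyl of either C1 epimer of 13 and assists loss of water, so both epimers should give the same ring B para-quinone methide 14, whose carbonyl oxygen stays bound to the P–OH while the P=O accepts the O–H of the ring A phenol; this oxygen then adds to the exocyclic carbon (oxa-1,6-addition) and ring B rearomatises. The closest known reaction type is the chiral phosphoric acid-catalysed 1,6-addition of nucleophiles to para-quinone methides generated in situ from 4-hydroxybenzylic alcohols. Pyran ring C closes in the 6-exo-trig mode, since the C=C bond that is attacked lies outside the ring being formed. The new stereocentre C2 is controlled by the chiral phosphate, which holds both reacting ends, and the substrate should reinforce it: in a chair-like transition state the ring D aryl at C4 sits pseudo-axial to avoid the peri 5-methoxy group and ring B sits equatorial, which is the 2,4-trans arrangement. The step needs facial selectivity at the planar C2 and attack by oxygen only; the second is secured because all three ring D oxygens are ethers, because both ortho positions of rings A and D carry oxygen so that no carbocycle of 5 or 6 members can form, and because low temperature and low acid loading should keep the product ether from re-ionising. Any 4-hydroxystyrene formed by tautomerisation of 14 should be returned to 14 by the same acid.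

Step 9
Reactants: 15 4-{(2S)-4-[2-(allyloxy)-4,6-bis(benzyloxy)phenyl]-5,7-dimethoxychroman-2-yl}phenol
Product: 16 (2S)-4-[2-(allyloxy)-4,6-bis(benzyloxy)phenyl]-2-[4-(benzyloxy)phenyl]-5,7-dimethoxychroman (2,4-trans)
Conditions: BnBr, K2CO3, DMF, 0 °C → rt
Reagents that add atoms: benzyl bromide, BrCc1ccccc1
Why: Williamson etherification of the only free phenol at or below room temperature, where the phenoxide should be alkylated faster than it can reopen ring C by expelling the ring A aryloxide, so C2 keeps its configuration.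

Step 10
Reactants: 16 (2S)-4-[2-(allyloxy)-4,6-bis(benzyloxy)phenyl]-2-[4-(benzyloxy)phenyl]-5,7-dimethoxychroman
Product: 17 3,5-bis(benzyloxy)-2-{(2S)-2-[4-(benzyloxy)phenyl]-5,7-dimethoxychroman-4-yl}phenol (2,4-trans)
Conditions: Pd(PPh3)4 (5 mol%), morpholine, THF, rt
Reagents that add atoms: none
Why: Tsuji–Trost-type deallylation, in which Pd(PPh3)4 (zerovalent palladium) ionises the allyl aryl ether and morpholine traps the π-allyl complex, while benzyl and methyl ethers are untouched.

Step 11
Reactants: 17 3,5-bis(benzyloxy)-2-{(2S)-2-[4-(benzyloxy)phenyl]-5,7-dimethoxychroman-4-yl}phenol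
Product: 19 4,6-bis(benzyloxy)-3-{(2S)-2-[4-(benzyloxy)phenyl]-5,7-dimethoxychroman-4-yl}-2-hydroxybenzaldehyde (2,4-trans), via hydroxymethyl phenol 18 (not isolated)
Conditions: MgCl2, Et3N, (CH2O)n, THF, 65 °C
Reagents that add atoms: paraformaldehyde (as formaldehyde), C=O
Why: Casnati–Skattebøl ortho-formylation, in which the magnesium phenoxide delivers formaldehyde to its only free ortho position and a second formaldehyde takes up hydride from 18 (Oppenauer-type), so ring A, which has no free phenol, should stay untouched and no acid meets the acid-labile C4–aryl and C2–O bonds.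

Step 12
Reactants: 19 4,6-bis(benzyloxy)-3-{(2S)-2-[4-(benzyloxy)phenyl]-5,7-dimethoxychroman-4-yl}-2-hydroxybenzaldehyde; 20 (E)-(2-bromovinyl)benzene
Product: 22 (E)-1-{4,6-bis(benzyloxy)-3-[(2S)-2-[4-(benzyloxy)phenyl]-5,7-dimethoxychroman-4-yl]-2-hydroxyphenyl}-3-phenylprop-2-en-1-ol (2,4-trans flavan; both carbinol epimers), via styryl Grignard reagent 21 (not isolated)
Conditions: 20 (3 equiv), Mg, THF, rt; then 19, THF, −40 → 0 °C; pH 7 buffer; used crude at once
Reagents that add atoms: none
Why: Grignard 1,2-addition to the salicylaldehyde (one equivalent is spent on the phenol), which brings in the styryl unit with its E geometry; the carbinol centre is not controlled because it is oxidised in step 13.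

Step 13
Reactants: 22 (E)-1-{4,6-bis(benzyloxy)-3-[(2S)-2-[4-(benzyloxy)phenyl]-5,7-dimethoxychroman-4-yl]-2-hydroxyphenyl}-3-phenylprop-2-en-1-ol
Product: 23 (E)-1-{4,6-bis(benzyloxy)-3-[(2S)-2-[4-(benzyloxy)phenyl]-5,7-dimethoxychroman-4-yl]-2-hydroxyphenyl}-3-phenylprop-2-en-1-one (2,4-trans flavan)
Conditions: MnO2 (activated, excess), CH2Cl2, rt
Reagents that add atoms: none
Why: MnO2 oxidises the allylic and benzylic alcohol selectively under neutral conditions to the hydrogen-bonded 2'-hydroxychalcone, before the alcohol can ionise to an ortho-quinone methide.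

Step 14
Reactants: 23 (E)-1-{4,6-bis(benzyloxy)-3-[(2S)-2-[4-(benzyloxy)phenyl]-5,7-dimethoxychroman-4-yl]-2-hydroxyphenyl}-3-phenylprop-2-en-1-one
Product: 24 (2S)-5,7-bis(benzyloxy)-8-{(2S)-2-[4-(benzyloxy)phenyl]-5,7-dimethoxychroman-4-yl}-2-phenylchroman-4-one (2,4-trans flavan)
Conditions: 1-[3,5-bis(trifluoromethyl)phenyl]-3-(6'-methoxycinchonan-9-yl)thiourea (9-epi, quinine- or quinidine-derived, 20 mol%, pseudo-enantiomer chosen for 2S at the flavanone), toluene, 0 °C → rt; stopped at full conversion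
Reagents that add atoms: none
Why: Asymmetric intramolecular oxa-Michael addition (chalcone–flavanone cyclisation) under bifunctional amine–thiourea catalysis, in which the thiourea binds the enone, the quinuclidine activates the only free phenol and the oxygen adds to one face of the β-carbon to set the flavanone C2 as S; the benzyl ether on the other ortho oxygen rules out closure to the 6-linked regioisomer.

Step 15
Reactants: 24 (2S)-5,7-bis(benzyloxy)-8-{(2S)-2-[4-(benzyloxy)phenyl]-5,7-dimethoxychroman-4-yl}-2-phenylchroman-4-one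
Product: 25 (2S)-5,7-dihydroxy-8-[(2S)-2-(4-hydroxyphenyl)-5,7-dimethoxychroman-4-yl]-2-phenylchroman-4-one (2,4-trans flavan; CNP0188217.1)
Conditions: H2 (1 atm), Pd/C (10% Pd on carbon), EtOAc/MeOH, rt; stopped after three equivalents of H2
Reagents that add atoms: none
Why: Hydrogenolysis of the three aryl benzyl ethers over Pd/C, which should be cleaved well before the cyclic benzylic C–O bonds, under neutral conditions that do not epimerise the flavanone C2.

**Compound list**
1 | 2,4,6-trihydroxybenzaldehyde | O=Cc1c(O)cc(O)cc1O | starting material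
2 | 2,4-bis(benzyloxy)-6-hydroxybenzaldehyde | O=Cc1c(O)cc(OCc2ccccc2)cc1OCc1ccccc1 | intermediate
3 | 2-(allyloxy)-4,6-bis(benzyloxy)benzaldehyde | C=CCOc1cc(OCc2ccccc2)cc(OCc2ccccc2)c1C=O | intermediate
4 | 2-{2-[2-(allyloxy)-4,6-bis(benzyloxy)phenyl]ethenyl}-1,3-dioxolane (E/Z mixture) | C=CCOc1cc(OCc2ccccc2)cc(OCc2ccccc2)c1C=CC1OCCO1 | intermediate
5 | (E)-3-[2-(allyloxy)-4,6-bis(benzyloxy)phenyl]prop-2-enal | C=CCOc1cc(OCc2ccccc2)cc(OCc2ccccc2)c1/C=C/C=O | intermediate
6 | 3,5-dimethoxyphenol | COc1cc(O)cc(OC)c1 | starting material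
7 | (3R)-3-[2-(allyloxy)-4,6-bis(benzyloxy)phenyl]-3-(2-hydroxy-4,6-dimethoxyphenyl)propanal | O=CC[C@H](c1c(O)cc(OC)cc1OC)c1c(OCC=C)cc(OCc2ccccc2)cc1OCc1ccccc1 | intermediate
8 | (4S)-4-[2-(allyloxy)-4,6-bis(benzyloxy)phenyl]-5,7-dimethoxychroman-2-ol (both C2 anomers) | COc1cc(OC)c2c(c1)OC(O)C[C@H]2c1c(OCC=C)cc(OCc3ccccc3)cc1OCc1ccccc1 | intermediate
9 | 4-bromophenol | Oc1ccc(Br)cc1 | starting material
10 | (4-bromophenoxy)(tert-butyl)dimethylsilane | CC(C)(C)[Si](C)(C)Oc1ccc(Br)cc1 | intermediate
11 | [4-(tert-butyldimethylsilyloxy)phenyl]magnesium bromide | CC(C)(C)[Si](C)(C)Oc1ccc([Mg]Br)cc1 | intermediate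
12 | (3R)-3-[2-(allyloxy)-4,6-bis(benzyloxy)phenyl]-1-[4-(tert-butyldimethylsilyloxy)phenyl]-3-(2-hydroxy-4,6-dimethoxyphenyl)propan-1-ol (both C1 epimers) | OC(C[C@H](c1c(O)cc(OC)cc1OC)c1c(OCC=C)cc(OCc2ccccc2)cc1OCc1ccccc1)c1ccc(O[Si](C)(C)C(C)(C)C)cc1 | intermediate
13 | (3R)-3-[2-(allyloxy)-4,6-bis(benzyloxy)phenyl]-3-(2-hydroxy-4,6-dimethoxyphenyl)-1-(4-hydroxyphenyl)propan-1-ol (both C1 epimers; key-step precursor) | OC(C[C@H](c1c(O)cc(OC)cc1OC)c1c(OCC=C)cc(OCc2ccccc2)cc1OCc1ccccc1)c1ccc(O)cc1 | intermediate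
14 | 4-{(3R)-3-[2-(allyloxy)-4,6-bis(benzyloxy)phenyl]-3-(2-hydroxy-4,6-dimethoxyphenyl)propylidene}cyclohexa-2,5-dien-1-one | O=C1C=CC(=CC[C@H](c2c(O)cc(OC)cc2OC)c2c(OCC=C)cc(OCc3ccccc3)cc2OCc2ccccc2)C=C1 | intermediate
15 | 4-{(2S)-4-[2-(allyloxy)-4,6-bis(benzyloxy)phenyl]-5,7-dimethoxychroman-2-yl}phenol (2,4-trans; key-step product) | COc1cc(OC)c2c(c1)O[C@H](c1ccc(O)cc1)C[C@H]2c1c(OCC=C)cc(OCc3ccccc3)cc1OCc1ccccc1 | intermediate
16 | (2S)-4-[2-(allyloxy)-4,6-bis(benzyloxy)phenyl]-2-[4-(benzyloxy)phenyl]-5,7-dimethoxychroman (2,4-trans) | COc1cc(OC)c2c(c1)O[C@H](c1ccc(OCc3ccccc3)cc1)C[C@H]2c1c(OCC=C)cc(OCc3ccccc3)cc1OCc1ccccc1 | intermediate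
17 | 3,5-bis(benzyloxy)-2-{(2S)-2-[4-(benzyloxy)phenyl]-5,7-dimethoxychroman-4-yl}phenol (2,4-trans) | COc1cc(OC)c2c(c1)O[C@H](c1ccc(OCc3ccccc3)cc1)C[C@H]2c1c(O)cc(OCc3ccccc3)cc1OCc1ccccc1 | intermediate
18 | 3,5-bis(benzyloxy)-2-{(2S)-2-[4-(benzyloxy)phenyl]-5,7-dimethoxychroman-4-yl}-6-(hydroxymethyl)phenol (2,4-trans) | COc1cc(OC)c2c(c1)O[C@H](c1ccc(OCc3ccccc3)cc1)C[C@H]2c1c(O)c(CO)c(OCc2ccccc2)cc1OCc1ccccc1 | intermediate
19 | 4,6-bis(benzyloxy)-3-{(2S)-2-[4-(benzyloxy)phenyl]-5,7-dimethoxychroman-4-yl}-2-hydroxybenzaldehyde (2,4-trans) | COc1cc(OC)c2c(c1)O[C@H](c1ccc(OCc3ccccc3)cc1)C[C@H]2c1c(O)c(C=O)c(OCc2ccccc2)cc1OCc1ccccc1 | intermediate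
20 | (E)-(2-bromovinyl)benzene | Br/C=C/c1ccccc1 | starting material
21 | (E)-styrylmagnesium bromide | Br[Mg]/C=C/c1ccccc1 | intermediate
22 | (E)-1-{4,6-bis(benzyloxy)-3-[(2S)-2-[4-(benzyloxy)phenyl]-5,7-dimethoxychroman-4-yl]-2-hydroxyphenyl}-3-phenylprop-2-en-1-ol (2,4-trans flavan; both carbinol epimers) | COc1cc(OC)c2c(c1)O[C@H](c1ccc(OCc3ccccc3)cc1)C[C@H]2c1c(O)c(C(O)/C=C/c2ccccc2)c(OCc2ccccc2)cc1OCc1ccccc1 | intermediate
23 | (E)-1-{4,6-bis(benzyloxy)-3-[(2S)-2-[4-(benzyloxy)phenyl]-5,7-dimethoxychroman-4-yl]-2-hydroxyphenyl}-3-phenylprop-2-en-1-one (2,4-trans flavan) | COc1cc(OC)c2c(c1)O[C@H](c1ccc(OCc3ccccc3)cc1)C[C@H]2c1c(O)c(C(=O)/C=C/c2ccccc2)c(OCc2ccccc2)cc1OCc1ccccc1 | intermediate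
24 | (2S)-5,7-bis(benzyloxy)-8-{(2S)-2-[4-(benzyloxy)phenyl]-5,7-dimethoxychroman-4-yl}-2-phenylchroman-4-one (2,4-trans flavan) | COc1cc(OC)c2c(c1)O[C@H](c1ccc(OCc3ccccc3)cc1)C[C@H]2c1c(OCc2ccccc2)cc(OCc2ccccc2)c2c1O[C@H](c1ccccc1)CC2=O | intermediate
25 | (2S)-5,7-dihydroxy-8-[(2S)-2-(4-hydroxyphenyl)-5,7-dimethoxychroman-4-yl]-2-phenylchroman-4-one (2,4-trans flavan; CNP0188217.1) | COc1cc(OC)c2c(c1)O[C@H](c1ccc(O)cc1)C[C@H]2c1c(O)cc(O)c2c1O[C@H](c1ccccc1)CC2=O | target

**Step count**
Total: 15 steps. Longest linear sequence: 14 steps (steps 1–4 and 6–15, from 2,4,6-trihydroxybenzaldehyde).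

**Steps most likely to fail**

Step 8 (key step). The quinone methide may tautomerise to the 4-hydroxystyrene and be lost to oligomers, or the facial selectivity at C2 may be poor or eroded by re-ionisation of the product ether. The fallback closes ring C by a stereospecific displacement instead of through a planar C2. It sets out from 12: MnO2 in CH2Cl2 should oxidise the benzylic carbinol to the (3R)-ketone F1. Asymmetric transfer hydrogenation with RuCl[(R,R)-TsDPEN](p-cymene) and HCO2H/Et3N should then give the single (1R,3R)-carbinol F2. An intramolecular Mitsunobu etherification (PPh3, DIAD, THF, 0 °C) should close ring C with inversion to the silyl-protected (2S)-2,4-trans flavan F3. TBAF/AcOH then brings the route back at 15.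

Step 4. Conjugate addition to the doubly ortho-substituted, electron-rich iminium ion may be slow and reversible, so conversion or the configuration at C4 may suffer. The fallback sets C4 by hydride delivery instead of aryl delivery. It sets out from 3 and 6: a Corey–Fuchs sequence (CBr4, PPh3, which should give the dibromoalkene F4; then n-BuLi and ethyl chloroformate) should give the ethyl arylpropiolate F5. Pd(OAc)2-catalysed hydroarylation and lactonisation with 6 in formic acid at rt should give the 4-arylcoumarin F6. CuH-catalysed asymmetric conjugate reduction (Cu(OAc)2, the DTBM-SEGPHOS enantiomer chosen for 4S, polymethylhydrosiloxane, t-BuOH) should give the (4S)-dihydrocoumarin F7. i-Bu2AlH at −78 °C then brings the route back at lactol 8.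

Step 14. Facial selectivity of the oxa-Michael closure may be low, or it may be eroded by retro-Michael opening under the basic catalyst. The fallback gives up catalyst control and relies on separation with recycling. It sets out from 23: cyclisation with NaOAc in EtOH at 60 °C should give 24 together with its flavanone C2 epimer, the (2R)-flavanone F8. The two are diastereomers because of the flavan centres and should separate by chromatography. F8 is returned to the same base, which re-equilibrates it through 23, and the route continues from 24.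

**Further compounds**
F1 | step 8 | (3R)-3-[2-(allyloxy)-4,6-bis(benzyloxy)phenyl]-1-[4-(tert-butyldimethylsilyloxy)phenyl]-3-(2-hydroxy-4,6-dimethoxyphenyl)propan-1-one | O=C(C[C@H](c1c(O)cc(OC)cc1OC)c1c(OCC=C)cc(OCc2ccccc2)cc1OCc1ccccc1)c1ccc(O[Si](C)(C)C(C)(C)C)cc1
F2 | step 8 | (1R,3R)-3-[2-(allyloxy)-4,6-bis(benzyloxy)phenyl]-1-[4-(tert-butyldimethylsilyloxy)phenyl]-3-(2-hydroxy-4,6-dimethoxyphenyl)propan-1-ol | O[C@H](C[C@H](c1c(O)cc(OC)cc1OC)c1c(OCC=C)cc(OCc2ccccc2)cc1OCc1ccccc1)c1ccc(O[Si](C)(C)C(C)(C)C)cc1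
F3 | step 8 | (2S)-4-[2-(allyloxy)-4,6-bis(benzyloxy)phenyl]-2-[4-(tert-butyldimethylsilyloxy)phenyl]-5,7-dimethoxychroman (2,4-trans) | COc1cc(OC)c2c(c1)O[C@H](c1ccc(O[Si](C)(C)C(C)(C)C)cc1)C[C@H]2c1c(OCC=C)cc(OCc3ccccc3)cc1OCc1ccccc1
F4 | step 4 | 1-(allyloxy)-3,5-bis(benzyloxy)-2-(2,2-dibromovinyl)benzene | BrC(Br)=Cc1c(OCC=C)cc(OCc2ccccc2)cc1OCc1ccccc1
F5 | step 4 | ethyl 3-[2-(allyloxy)-4,6-bis(benzyloxy)phenyl]prop-2-ynoate | CCOC(=O)C#Cc1c(OCC=C)cc(OCc2ccccc2)cc1OCc1ccccc1
F6 | step 4 | 4-[2-(allyloxy)-4,6-bis(benzyloxy)phenyl]-5,7-dimethoxy-2H-chromen-2-one | COc1cc(OC)c2c(c1)OC(=O)C=C2c1c(OCC=C)cc(OCc3ccccc3)cc1OCc1ccccc1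
F7 | step 4 | (4S)-4-[2-(allyloxy)-4,6-bis(benzyloxy)phenyl]-5,7-dimethoxychroman-2-one | COc1cc(OC)c2c(c1)OC(=O)C[C@H]2c1c(OCC=C)cc(OCc3ccccc3)cc1OCc1ccccc1
F8 | step 14 | (2R)-5,7-bis(benzyloxy)-8-{(2S)-2-[4-(benzyloxy)phenyl]-5,7-dimethoxychroman-4-yl}-2-phenylchroman-4-one (2,4-trans flavan) | COc1cc(OC)c2c(c1)O[C@H](c1ccc(OCc3ccccc3)cc1)C[C@H]2c1c(OCc2ccccc2)cc(OCc2ccccc2)c2c1O[C@@H](c1ccccc1)CC2=O
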